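41.0 kJ mol⁻¹ is the gap to watch when you repeat these flasks: the activation energy of solvolysis of the intermediate is higher than that of its capture by first nucleophile by this much.

| setting | gamma | delta | theta |
|---|---|---|---|
| starting material | 1.0 M | 1.0 M | 1.0 M |
| first nucleophile | 0.800 M | 0.800 M | 0.800 M |
| second nucleophile | 1.20 M | 1.20 M | 1.20 M |
| temperature | 90 °C | 120 °C | 60 °C |
| time | 20 s | 20 s | 20 s |

* the flask with the highest amount of target, in percent of the starting material charged ("all alike" if they lie within 1.5 percentage points) (gamma / delta / theta / all alike)
* final target, as a percentage of the starting material charged, in gamma
* final target, as a percentage of the starting material charged, in delta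
* final target, as a percentage of the starting material charged, in theta

- amounts and yields of target count crystals and idle adduct too
- given per volume of solution although it is solid: crystals
- the list of constants is for 90 °C, to be carried to other temperatures by the activation energies and enthalpies

    crystals ⇌ target, rate k1*(cs1 - [target]) while solid is left; crystals form when [target] > cs1 (cs1 = 42 mM, k1 = 2.8 s⁻¹)
    first nucleophile + target ⇌ idle adduct, settled at all times (K2 = 0.54 M⁻¹, ΔH2 = −32.0 kJ mol⁻¹)
    second nucleophile + intermediate → other capture product (k3 = 4.1 M⁻¹ s⁻¹, Ea3 = 60.0 kJ mol⁻¹)
    starting material → intermediate (k4 = 0.16 s⁻¹, Ea4 = 93.0 kJ mol⁻¹)
    intermediate → solvolysis product (k5 = 1.2 s⁻¹, Ea5 = 97.0 kJ mol⁻¹)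
    first nucleophile + intermediate → target (k6 = 4.1 M⁻¹ s⁻¹, Ea6 = 56.0 kJ mol⁻¹)
    (constants at 90 °C)

Starting material gives the intermediate, which has several exits: first nucleophile turns it into target, second nucleophile into other capture product, and on its own it becomes solvolysis product. Here is what each given number is worth, by my own reckoning.

Crystals and idle adduct count as target, so the solubility and dissolution coefficient just shift target between forms. Reckoned at saturation with the full charge in gamma, the adduct holds 18.1 mM, far less than the 0.800 M of first nucleophile charged, so I leave it out.

The half-life of starting material is 0.413 s in delta, far shorter than the 20 s run, so an error in it shifts delta little. In theta it is 69.4 s, longer than the run, so theta's target follows this constant nearly in proportion, and you need its activation energy well.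

In gamma the exits together run at 9.40 s⁻¹, faster than the 0.16 s⁻¹ that feeds them, so the intermediate passes straight on, and dividing one exit rate by their sum removes time. Their ratios count, not their sizes. Second nucleophile's constant over first's moves just to 1.11 at delta's temperature. Solvolysis over first nucleophile's constant goes from 0.0862 M in theta to 0.825 M in delta.

So, with the charges held, first nucleophile's exit rate over the sum of the exits gives 27.1 % in delta. This is the target share, the selectivity for target. It is 34.9 % in gamma and 41.0 % in theta. Multiplied by the part of starting material converted, my figures are 33.5 % for gamma, 27.1 % for delta and 7.42 % for theta, so I expect gamma highest.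

The forecast also names gamma, with 32 % there, 25.6 % in delta and 7.4 % in theta. It says “I treated the intermediate as steady-state with both nucleophiles depleting”, whereas I held the charges, and its gamma and delta figures stand below mine.

The simulation gives gamma highest, with 31.9 % there, 25.6 % in delta and 7.04 % in theta.

Delta has 0 % of its starting material left at the end, and its target stands somewhat below the target share of 27.1 %. A neighbour of delta is charged with 3.0 M of second nucleophile instead of 1.20 M. With that charge in the sum of exits, the target share reckons to 16.2 %. That neighbour ends with 15.9 % target and 65.7 % other capture product.

The numbers of this flask come from no measurement; the run is a simulation.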